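The constants of this flask were not given, so I turned the question round: what would the readings have to show for Thursday's flask to reach half of its substrate as target?

| flask | substrate | partner | time |
|---|---|---|---|
| Monday's | 1.00 M | 1.00 M |  |
| Tuesday's | 0.600 M | 0.600 M |  |
| Friday's | 1.00 M | 3.00 M |  |
| Wednesday's | 2.00 M | 1.00 M |  |
| Thursday's | 1.00 M | 1.00 M | 72 h |

| run | time / h | [target] / M |
|---|---|---|
| Monday's run | 1.4 | 0.059 |
| Monday's run | 4.2 | 0.200 |
| Monday's run | 7.9 | 0.314 |
| Monday's run | 13 | 0.357 |
| Monday's run | 18 | 0.383 |
| Tuesday's run | 1.4 | 0.032 |
| Tuesday's run | 4.2 | 0.103 |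
| Tuesday's run | 7.9 | 0.162 |
| Tuesday's run | 13 | 0.194 |
| Tuesday's run | 18 | 0.217 |
| Friday's run | 1.4 | 0.103 |
| Friday's run | 4.2 | 0.313 |
| Friday's run | 7.9 | 0.444 |
| Friday's run | 13 | 0.510 |
| Friday's run | 18 | 0.555 |
| Wednesday's run | 1.4 | 0.116 |
| Wednesday's run | 4.2 | 0.339 |
| Wednesday's run | 7.9 | 0.484 |
| Wednesday's run | 13 | 0.530 |
| Wednesday's run | 18 | 0.530 |

(scatter of a reading: 0.01 M)

- Overall: substrate + partner -> target.
- Constant volume, constant temperature.
- "The second partner" is partner.
- An order is taken over about fifteen percent of the charge, up and down.

1. apparent order in [partner] of the starting rate, round the charge of the Monday's run (the rate where two percent of its substrate have turned into target)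
2. apparent order in [substrate] of the starting rate, round the charge of the Monday's run (the rate where two percent of its substrate have turned into target) (one fixed amount of target, the same in the runs compared)
3. target in the Thursday's run at 72 h, as a share of the substrate charged

Thursday's charge is Monday's, so I took Monday's last reading, 0.383 M at 18 h, as Thursday's too. Late in a run the gain fades like the output of a first-order lag. To beat the scatter I summed the gains over the runs, 0.187 M from 7.9 h to 13 h and 0.0940 M from 13 h to 18 h.

τ = gap between mid-times / ln(earlier rate / later rate) = 7.56 h

I called τ the tail constant, the time in which the late rate of target making falls by a factor e. It is a reading and carries their scatter. Monday's last gain then gave what was still to come: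

remainder = last gain / (exp(last interval / τ) − 1) = 0.0277 M

That put Thursday at 41.1%. Reaching half needed a remainder of 0.117 M, which takes a τ of 24.9 h, 3.29 times the one I read.

Carrying Friday's gain after 7.9 h forward with the same τ, I put Friday's half of its substrate at 12.0 h.

The forecast gave 0.42 for the order in partner, 0.8 for the order in substrate and 43% for Thursday, on a tail “roughly halving every 5 h”. My share stood lower than its share.

The flask gave 0.52 in partner, higher than the forecast, and 0.62 in substrate, lower than the forecast. Thursday came to 39.7%, within the forecast's margin.

    substrate → intermediate (0.1555 h⁻¹)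
    intermediate + partner → target (0.6660 L mol⁻¹ h⁻¹)
    intermediate → side product (0.05868 h⁻¹)
    partner → lost reagent (0.1130 h⁻¹)
    2 substrate → homo dimer (0.1055 L mol⁻¹ h⁻¹)

Friday's half came at 11.6 h, against my 12.0 h. Thursday's 72 h lay 7.14 tail constants of 7.56 h beyond Monday's last reading. Thursday's 39.7% fell short of half because partner went over to lost reagent. In the run without that conversion, Thursday's flask passed half, at 56.0%.

The earlier runs and the new flask come from a simulation with made-up constants, and the scatter is random.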